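SEM = 2-(trimethylsilyl)ethoxymethyl (CH2OCH2CH2SiMe3). Remark: the target is taken as the free base; its imidazole N–H is tautomeric, so the 2,4- and 2,5-disubstituted descriptions are the same compound.

## Analysis of the target

Nortopsentin B (11) is an achiral, fully aromatic tris-heterocycle. A central imidazole carries a 6-bromoindol-3-yl group at C2 and an unsubstituted indol-3-yl group at C4. There is no stereocenter, and no ring is fused across the three units. The only skeletal bonds between rings are two heteroaryl–heteroaryl C–C bonds: bromoindole C3 to imidazole C2, and imidazole C4 to indole C3.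

The sensitive groups are three acidic N–H groups, two electron-rich indoles with free C2 positions (acid, electrophiles, oxidants), and the aryl C–Br bond. That bond is at risk from zerovalent palladium at high temperature, from alkyllithium reagents and from hydrogenolysis.

The difficulty is differentiation. The two indoles differ by a single bromine that cannot be placed selectively at C6 by late electrophilic bromination, so it has to arrive with its ring and survive every later step.

The plan rests on the bond from bromoindole C3 to imidazole C2. Imidazole C2 lies between both nitrogens and is the most acidic C–H of an N1-protected imidazole. Bromoindole C3 corresponds to the C3 ketone of 6-bromoisatin (6), which already holds bromine at C6. One partner is therefore a natural carbanion and the other a natural electrophile, and only the oxidation level of the oxindole has to be corrected afterwards.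

## Retrosynthetic reasoning

**11 from 10.** The two N–H bonds of the imidazole and the plain indole are the last to be uncovered. Both nitrogens carry SEM groups in 10, so one fluoride-induced cleavage frees them together. The bromoindole N–H is already free in 10. The forward step must cleave two N–C aminal bonds without touching C–Br.

**10 from 9.** The bromoindole ring is traced back to a 3-hydroxyoxindole. No bond of the skeleton is cut. C2 is raised to the lactam carbonyl and C3 gains a hydroxyl. This turns the aromatic C3, which has no polarity handle, into the carbinol carbon of a ketone adduct. The forward reaction is a hydride reduction of the lactam in which the C3 oxygen is lost during aromatization. The stereocenter of 9 disappears there, so it never needs control.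

**9 from 5 and 6 (through 7 and 8).** The bond between oxindole C3 and imidazole C2 is cut. It is chosen over the imidazole C4 to indole C3 bond because it is the one attached to the brominated ring. Cutting here lets the bromine come from the commercial ketone 6 with its position fixed. The imidazole half becomes the 2-lithio species 7, made from 5 by deprotonation. The isatin half is used as its sodium amidate 8, which masks the N–H and switches off the lactam carbonyl. The forward reaction must be a clean 1,2-addition with no halogen–metal exchange.

**5 from 4.** Two N–C bonds to the SEM groups are cut. The protecting group is chosen because it survives an alkyllithium, assists lithiation at imidazole C2 through its oxygen, and leaves both nitrogens in one final operation. On the imidazole the alkylation should go to the nitrogen remote from the indolyl group.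

**4 from 2 and 3.** The imidazole ring is opened at both C–N bonds of the C4–C5 unit. C4 and C5 come from the bromoketone 2, and the whole N1–C2–N3 unit comes from one molecule of formamidine acetate (3). An amidine is chosen because it carries both nitrogens and the C2 carbon already joined, so the ring closes by one substitution and one condensation under mild conditions. This builds the unbrominated half, which has no selectivity problem, in one step.

**2 from 1.** The C–Br bond of the side chain is cut, leading to commercial 3-acetylindole (1). The 3-acyl group deactivates the indole ring, so bromination is expected on the methyl group.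

## Alternatives that were turned down

**Alternative 1: münchnone cycloaddition to build the imidazole.**
- Disconnection: the imidazole itself is cut at C4–C5 and C2–N3.
- Forward key step: the N-acyl-N-(2,4-dimethoxybenzyl)glycine A2, which carries the 6-bromo-1-tosylindole-3-carbonyl group, is cyclodehydrated to a münchnone. This adds as a 1,3-dipole to the N-tosyl imine A3 of 1-tosylindole-3-carbaldehyde. Loss of CO2 and toluenesulfinate gives the fully substituted imidazole A1.
- For: the ring is assembled convergently with both indoles attached. The regiochemistry follows from the mechanism (acyl carbon becomes C2, imine carbon becomes C4). No strongly basic organometallic and no palladium come near the C–Br bond. On these two points it is stronger than the chosen route.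
- Against: A2 and A3 each need several operations from commercial indoles, with the brominated half first raised to the acid oxidation level. The münchnone is in equilibrium with an acylamino ketene, which can give β-lactams with the imine or self-condense. The imine carbon of A3 is conjugated to the indole nitrogen and is only a moderate dipolarophile even with the sulfonyl groups. A1 carries three protecting groups of two kinds. The dimethoxybenzyl group needs strong acid on an indole-rich substrate and the tosyl groups need base.
- Comparison: the chosen route offers roughly half the operations, one protecting group type removed in one step, and a commercial building block that brings the bromine in the bond-forming step.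

**Alternative 2: titanium reductive oxo-amide coupling to close the bromoindole.**
- Disconnection: the C2–C3 bond of the bromoindole.
- Forward key step: the keto formanilide A5 is treated with low-valent titanium from TiCl3 and zinc (Fürstner indole synthesis). The ketone and formamide carbonyls couple and the pyrrole ring closes to give A4, which is constitutionally identical with 10.
- For: the indole is made aromatic directly with its N–H free and bromine fixed by the benzene precursor. This is a real advantage over the chosen route, whose aromatization depends on a double deoxygenation.
- Against: the ketone of A5 is attached to imidazole C2. It would most plausibly be made by acylating the same lithiated imidazole 7 with an ortho-aminobenzoyl electrophile that carries the bromine, so the organolithium step is not avoided. Formylation and the titanium step then add operations. A5 is a chelating 2-acylimidazole, which can bind titanium unproductively. The Lewis-acidic, HCl-releasing titanium medium also puts the two SEM aminals at risk.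
- Comparison: the chosen route reaches the same intermediate 10 from 5 in two steps with reagents that leave SEM alone.

**Alternative 3: direct C–H arylation of imidazole C5.**
- Disconnection: the bond between the imidazole and the plain indole.
- Forward key step: the 2-(6-bromo-1-tosylindol-3-yl)imidazole A7 is arylated at C5–H by 3-iodo-1-tosylindole A8 under Pd(OAc)2, a phosphine, pivalate and K2CO3 (concerted metalation–deprotonation). The product is A6, in which the SEM nitrogen is flanked by both aryl groups.
- For: it is modular and uses no cryogenic organometallic in the coupling, which would suit analogue work better than the chosen route. C5 is the intrinsically preferred site once C2 is blocked.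
- Against: A7 contains an aryl bromide that must survive zerovalent palladium at the high temperatures typical of such arylations. Iodide reacts faster than bromide, but the margin narrows as the temperature rises and oligomerization becomes possible. A8 is an electron-rich heteroaryl iodide prone to protodeiodination. Making A7 already requires the bromoindole C3 to imidazole C2 bond, which is the hard bond of the molecule. Two kinds of protecting group need two deprotections.
- Comparison: the chosen route never exposes the C–Br bond to palladium and makes the hard bond directly from a ketone that is bought with bromine in place.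

Key step: step 4

## Route

**Step 1**
Reactants: 1 3-acetylindole [1-(1H-indol-3-yl)ethanone]
Product: 2 3-(bromoacetyl)indole [2-bromo-1-(1H-indol-3-yl)ethanone]
Conditions: CuBr2 (2.1 equiv), EtOAc/CHCl3, reflux
Reagents that add atoms: CuBr2, Br[Cu]Br
Why: α-Bromination of an aryl methyl ketone by CuBr2 through the copper-bound enol; the 3-acyl group makes the indole a vinylogous amide that resists ring bromination, and the heterogeneous reagent should stop at the monobromide.

**Step 2**
Reactants: 2 3-(bromoacetyl)indole; 3 formamidine acetate
Product: 4 4-(1H-indol-3-yl)-1H-imidazole
Conditions: HC(=NH)NH2·AcOH (4 equiv), liq. NH3, sealed pressure vessel, 45 °C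
Reagents that add atoms: none
Why: Amidine/α-halo ketone imidazole synthesis: formamidine, set free from its acetate by ammonia, displaces bromide with one nitrogen, the other nitrogen condenses with the ketone, and loss of water aromatizes the ring, so N1, C2 and N3 all come from one molecule of 3. Only the α-halo ketone is electrophilic and the indole N–H is not deprotonated by ammonia, so it needs no protection.

**Step 3**
Reactants: 4 4-(1H-indol-3-yl)-1H-imidazole
Product: 5 1-SEM-4-(1-SEM-indol-3-yl)imidazole
Conditions: NaH (2.4 equiv), THF/DMF, 0 °C; SEMCl (2.2 equiv), 0 °C → rt
Reagents that add atoms: 2-(trimethylsilyl)ethoxymethyl chloride (SEMCl), C[Si](C)(C)CCOCCl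
Why: Double N-alkylation (SN2 at the chloromethyl ether) of the indolide/imidazolide dianion, which takes up two molecules of SEMCl. On the imidazole the nitrogen remote from the indolyl group should react for steric reasons, giving the 1,4-isomer; any minor 1,5-isomer is removed by chromatography.

**Step 4**
Reactants: 5 1-SEM-4-(1-SEM-indol-3-yl)imidazole; 6 6-bromoisatin
Product: 9 racemic 6-bromo-3-hydroxy-3-[1-SEM-4-(1-SEM-indol-3-yl)imidazol-2-yl]indolin-2-one, via C2-lithiated imidazole 7 (not isolated), via sodium 6-bromoisatinate 8 (not isolated)
Conditions: 5, n-BuLi (1.0 equiv), THF, −78 °C; separately 6 (1.3 equiv), NaH (1.3 equiv), THF, 0 °C; 7 cannulated onto 8 at −78 °C, then → 0 °C; sat. aq NH4Cl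
Reagents that add atoms: none
Why: n-BuLi deprotonates 5 at imidazole C2, the C–H flanked by both ring nitrogens and within reach of the lithium-coordinating SEM oxygen; indole C2–H needs a stronger base or a higher temperature and should be left alone by one equivalent at −78 °C. Compound 6 is converted separately into its sodium amidate 8, so that the acidic N–H cannot quench 7 and the lactam carbonyl, now part of an amidate, is no longer electrophilic. Carbanion 7 then adds 1,2 to the only remaining ketone, C3 of 8, forming the bond between bromoindole C3 and imidazole C2, and protonation on work-up gives 9. The closest known reaction type is the addition of aryl- and heteroaryllithium or Grignard reagents to N-metalated isatins to give 3-substituted 3-hydroxyoxindoles, together with the trapping of 2-lithio-1-SEM-imidazoles by ketones. No ring is closed. The new stereocenter at oxindole C3 forms without control as a racemate and needs none, because it is planarized in step 5. The step needs chemoselectivity against bromine–lithium exchange: no n-BuLi remains when the bromide is introduced, and exchange between 7 and the aryl bromide would trade a stabilized imidazol-2-yl anion for a less stabilized aryl anion, so it is uphill and slow at −78 °C. The position of bromine is secured by the substrate, since it is in place at C6 of the isatin.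

**Step 5**
Reactants: 9 racemic 6-bromo-3-hydroxy-3-[1-SEM-4-(1-SEM-indol-3-yl)imidazol-2-yl]indolin-2-one
Product: 10 6-bromo-3-[1-SEM-4-(1-SEM-indol-3-yl)imidazol-2-yl]-1H-indole
Conditions: BH3·THF (6 equiv), THF, 0 → 50 °C; MeOH, 60 °C
Reagents that add atoms: none
Why: Borane reduction of a 3-substituted 3-hydroxyoxindole to the 3-substituted indole: the lactam carbonyl is reduced through the O-borylated hemiaminal to the indoline level, and the tertiary benzylic C3–O bond, assisted by the aniline nitrogen, is lost together with a C2 proton to give the aromatic ring, which erases the stereocenter. Borane should not touch the aryl bromide, the SEM aminals or the heteroaromatic rings, and warm methanol breaks the borane adduct at imidazole N3.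

**Step 6**
Reactants: 10 6-bromo-3-[1-SEM-4-(1-SEM-indol-3-yl)imidazol-2-yl]-1H-indole
Product: 11 nortopsentin B [6-bromo-3-[4-(1H-indol-3-yl)-1H-imidazol-2-yl]-1H-indole]
Conditions: TBAF (1 M in THF, 10 equiv), H2NCH2CH2NH2, DMF, 80 °C; aqueous work-up
Reagents that add atoms: none
Why: Fluoride attacks silicon in each SEM group; fragmentation releases fluorotrimethylsilane, ethylene and formaldehyde and leaves the indolide and imidazolide, which are protonated on work-up. Ethylenediamine traps formaldehyde so that it cannot re-add to nitrogen or to electron-rich indole carbons, and the C–Br bond is inert to fluoride.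

## Compound list

1 | 3-acetylindole | CC(=O)c1c[nH]c2ccccc12 | starting material
2 | 3-(bromoacetyl)indole | O=C(CBr)c1c[nH]c2ccccc12 | intermediate
3 | formamidine acetate | CC(=O)O.NC=N | starting material
4 | 4-(1H-indol-3-yl)-1H-imidazole | c1nc(-c2c[nH]c3ccccc23)c[nH]1 | intermediate
5 | 1-SEM-4-(1-SEM-indol-3-yl)imidazole | C[Si](C)(C)CCOCn1cnc(-c2cn(COCC[Si](C)(C)C)c3ccccc23)c1 | intermediate
6 | 6-bromoisatin | O=C1Nc2cc(Br)ccc2C1=O | starting material
7 | 2-lithio-1-SEM-4-(1-SEM-indol-3-yl)imidazole (not isolated) | [Li]c1nc(-c2cn(COCC[Si](C)(C)C)c3ccccc23)cn1COCC[Si](C)(C)C | intermediate
8 | sodium 6-bromoisatinate, N-sodio salt of 6 (not isolated) | [Na+].O=C1[N-]c2cc(Br)ccc2C1=O | intermediate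
9 | racemic 6-bromo-3-hydroxy-3-[1-SEM-4-(1-SEM-indol-3-yl)imidazol-2-yl]indolin-2-one | O=C1Nc2cc(Br)ccc2C1(O)c1nc(-c2cn(COCC[Si](C)(C)C)c3ccccc23)cn1COCC[Si](C)(C)C | intermediate
10 | 6-bromo-3-[1-SEM-4-(1-SEM-indol-3-yl)imidazol-2-yl]-1H-indole | Brc1ccc2c(-c3nc(-c4cn(COCC[Si](C)(C)C)c5ccccc45)cn3COCC[Si](C)(C)C)c[nH]c2c1 | intermediate
11 | nortopsentin B | Brc1ccc2c(-c3nc(-c4c[nH]c5ccccc45)c[nH]3)c[nH]c2c1 | target

## Step count and risk

Total steps: 6. Longest linear sequence: 6 (1 → 2 → 4 → 5 → 9 → 10 → 11); 3 enters at step 2 and 6 at step 4, both as commercial compounds.

**Step 4 (key step).** The most likely failure is incomplete addition. The amidate 8 is sparingly soluble in THF and its ketone is deactivated by the neighbouring anionic nitrogen, so 7 may be protonated or decompose before it adds. A second risk is bromine–lithium exchange if any alkyllithium survives the metalation.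

Fallback: the carbonyl addition is replaced by a Negishi cross-coupling, setting out from 5.
- Compound 5 is lithiated as before to 7 and transmetalated with ZnCl2 to the imidazol-2-ylzinc chloride F1.
- The partner is made from commercial 6-bromoindole F2: iodination at C3 (I2, KOH, DMF) gives 6-bromo-3-iodo-1H-indole F3, and Boc2O/DMAP gives tert-butyl 6-bromo-3-iodoindole-1-carboxylate F4.
- Coupling of F1 with F4 under Pd(PPh3)4 (zerovalent palladium) in THF at 25–50 °C should occur at the C–I bond, which undergoes oxidative addition far faster than C–Br at this temperature. It gives the N-Boc biaryl F5.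
- K2CO3 in MeOH removes the Boc group and returns the route at 10, bypassing step 5 as well.

**Step 5.** The likely problems are stalling at the indolin-3-ol stage when the tertiary C3 oxygen is not lost, over-reduction to the indoline, and sequestration of borane by imidazole N3.

Fallback: reduction and aromatization are separated, setting out from 9.
- Compound 9 is reduced with BH3·SMe2 in refluxing THF to the amine oxidation level, and the racemic indolin-3-ol F6 is isolated.
- F6 is dehydrated in a separate step with pyridinium p-toluenesulfonate in toluene at 80 °C. Ionization at C3 is assisted by the aniline nitrogen, and loss of a C2 proton gives the indole.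
- Material that has gone on to the racemic indoline F7 is dehydrogenated with MnO2 in CH2Cl2.
- Both streams return to the route at 10.

**Step 2.** Ammonia, present as the solvent, can compete with formamidine for the C–Br bond, and the resulting free α-amino ketone would self-condense to a dihydropyrazine. Ring closure may also be slow, because the ketone is deactivated as a vinylogous amide by the indole nitrogen.

Fallback: a Marckwald sequence that keeps the amino ketone protonated, setting out from 2.
- NaN3 in acetone/water gives 2-azido-1-(1H-indol-3-yl)ethanone F8.
- Hydrogenation (H2, Pd/C, HCl/MeOH) gives 2-amino-1-(1H-indol-3-yl)ethanone hydrochloride F9, kept as the salt to prevent self-condensation.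
- KSCN in hot aqueous AcOH closes 4-(1H-indol-3-yl)-1,3-dihydroimidazole-2-thione F10.
- Raney nickel in refluxing EtOH removes sulfur and returns the route at 4.

**Step 6.** Cleavage at the indole nitrogen may be incomplete, leaving mono-SEM or N-hydroxymethyl material, and formaldehyde may re-add to the product.

Fallback: the fluoride fragmentation is replaced by a two-stage acidolysis, setting out from 10.
- TFA in CH2Cl2 at room temperature cleaves the silylethyl parts and should give the bis(N-hydroxymethyl) compound F11.
- After evaporation, F11 is treated with aqueous NH3 in MeOH, which releases formaldehyde from both nitrogens and returns the route at 11.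
- The acid stage carries a risk of electrophilic attack at indole C2, which is why it is the reserve and not the first choice.

## Further compounds

F1 | step 4 | [1-SEM-4-(1-SEM-indol-3-yl)imidazol-2-yl]zinc chloride | Cl[Zn]c1nc(-c2cn(COCC[Si](C)(C)C)c3ccccc23)cn1COCC[Si](C)(C)C
F2 | step 4 | 6-bromoindole | Brc1ccc2cc[nH]c2c1
F3 | step 4 | 6-bromo-3-iodo-1H-indole | Brc1ccc2c(I)c[nH]c2c1
F4 | step 4 | tert-butyl 6-bromo-3-iodoindole-1-carboxylate | CC(C)(C)OC(=O)n1cc(I)c2ccc(Br)cc21
F5 | step 4 | tert-butyl 6-bromo-3-[1-SEM-4-(1-SEM-indol-3-yl)imidazol-2-yl]indole-1-carboxylate | CC(C)(C)OC(=O)n1cc(-c2nc(-c3cn(COCC[Si](C)(C)C)c4ccccc34)cn2COCC[Si](C)(C)C)c2ccc(Br)cc21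
F6 | step 5 | racemic 6-bromo-3-[1-SEM-4-(1-SEM-indol-3-yl)imidazol-2-yl]indolin-3-ol | OC1(CNc2cc(Br)ccc21)c1nc(-c2cn(COCC[Si](C)(C)C)c3ccccc23)cn1COCC[Si](C)(C)C
F7 | step 5 | racemic 6-bromo-3-[1-SEM-4-(1-SEM-indol-3-yl)imidazol-2-yl]indoline | Brc1ccc2c(c1)NCC2c1nc(-c2cn(COCC[Si](C)(C)C)c3ccccc23)cn1COCC[Si](C)(C)C
F8 | step 2 | 2-azido-1-(1H-indol-3-yl)ethanone | [N-]=[N+]=NCC(=O)c1c[nH]c2ccccc12
F9 | step 2 | 2-amino-1-(1H-indol-3-yl)ethanone hydrochloride | Cl.NCC(=O)c1c[nH]c2ccccc12
F10 | step 2 | 4-(1H-indol-3-yl)-1,3-dihydroimidazole-2-thione | S=c1[nH]cc(-c2c[nH]c3ccccc23)[nH]1
F11 | step 6 | 6-bromo-3-[1-(hydroxymethyl)-4-[1-(hydroxymethyl)indol-3-yl]imidazol-2-yl]-1H-indole | OCn1cc(-c2cn(CO)c(-c3c[nH]c4cc(Br)ccc34)n2)c2ccccc21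
A1 | alternative 1 | 1-(2,4-dimethoxybenzyl)-2-(6-bromo-1-tosylindol-3-yl)-4-(1-tosylindol-3-yl)imidazole | COc1ccc(Cn2cc(-c3cn(S(=O)(=O)c4ccc(C)cc4)c4ccccc34)nc2-c2cn(S(=O)(=O)c3ccc(C)cc3)c3cc(Br)ccc23)c(OC)c1
A2 | alternative 1 | N-(6-bromo-1-tosylindole-3-carbonyl)-N-(2,4-dimethoxybenzyl)glycine | COc1ccc(CN(CC(=O)O)C(=O)c2cn(S(=O)(=O)c3ccc(C)cc3)c3cc(Br)ccc23)c(OC)c1
A3 | alternative 1 | N-tosyl imine of 1-tosylindole-3-carbaldehyde | Cc1ccc(cc1)S(=O)(=O)N=Cc1cn(S(=O)(=O)c2ccc(C)cc2)c2ccccc12
A4 | alternative 2 | 6-bromo-3-[1-SEM-4-(1-SEM-indol-3-yl)imidazol-2-yl]-1H-indole (identical with 10) | Brc1ccc2c(-c3nc(-c4cn(COCC[Si](C)(C)C)c5ccccc45)cn3COCC[Si](C)(C)C)c[nH]c2c1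
A5 | alternative 2 | N-[5-bromo-2-[1-SEM-4-(1-SEM-indol-3-yl)imidazole-2-carbonyl]phenyl]formamide | O=CNc1cc(Br)ccc1C(=O)c1nc(-c2cn(COCC[Si](C)(C)C)c3ccccc23)cn1COCC[Si](C)(C)C
A6 | alternative 3 | 1-SEM-2-(6-bromo-1-tosylindol-3-yl)-5-(1-tosylindol-3-yl)imidazole | C[Si](C)(C)CCOCn1c(-c2cn(S(=O)(=O)c3ccc(C)cc3)c3ccccc23)cnc1-c1cn(S(=O)(=O)c2ccc(C)cc2)c2cc(Br)ccc12
A7 | alternative 3 | 1-SEM-2-(6-bromo-1-tosylindol-3-yl)imidazole | C[Si](C)(C)CCOCn1ccnc1-c1cn(S(=O)(=O)c2ccc(C)cc2)c2cc(Br)ccc12
A8 | alternative 3 | 3-iodo-1-tosylindole | Cc1ccc(cc1)S(=O)(=O)n1cc(I)c2ccccc12
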